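The 36‑membered lactone is disconnected not at the ester but at C17–C18. C17 is an isolated carbinol in the run of 1,5‑related hydroxyls, and C18–C20 are plain ring methylenes. An (E)‑C18=C19 alkenyl iodide and a C17 aldehyde, held in one ester‑linked chain, can therefore be joined by a ligand‑controlled Ni/Cr‑mediated (Nozaki–Hiyama–Kishi) addition. This single operation closes the macrocycle far from the lactone, forms C17–C18 and sets C17; hydrogenation later erases the alkene. The precursor is the seco ester of a C1–C17 aldehyde acid (iterative allylboration/hydroformylation) with a C18–C40 iodoalkenol, whose C21 and C29 carbinols come from one epoxide‑derived building block.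

Key step: step 31

Remark: locants C1–C40 are those of the seco acid of the target (C1 lactone carbonyl, C35 lactone carbinol, C36–C40 side chain); where CIP priorities shift along the route the SMILES strings define the configuration, and compounds 1 and 14 are taken as commercially available.

**C1–C17 aldehyde acid (steps 1–12)**

Step 1
Reactants: 1 methyl hydrogen (R)-3-methylglutarate
Product: 2 methyl (3R)-5-hydroxy-3-methylpentanoate
Conditions: BH3·SMe2, THF, 0 °C → rt; MeOH quench; used at once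
Reagents that add atoms: none
Why: Chemoselective borane reduction of the carboxylic acid (via the acyloxyborane) beside the methyl ester should give the hydroxy ester with C3 untouched; immediate use avoids δ‑lactonisation.

Step 2
Reactants: 2 methyl (3R)-5-hydroxy-3-methylpentanoate
Product: 3 methyl (3R)-3-methyl-5-oxopentanoate
Conditions: TEMPO (10 mol %), PhI(OAc)2, CH2Cl2, rt
Reagents that add atoms: none
Why: Oxoammonium (TEMPO) oxidation of the primary alcohol should stop at the aldehyde under neutral conditions.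

Step 3
Reactants: 3 methyl (3R)-3-methyl-5-oxopentanoate
Product: 4 methyl (3R,5R)-5-hydroxy-3-methyloct-7-enoate
Conditions: (+)-Ipc2BOMe (from (−)-α-pinene), allylMgBr, Et2O, 0 °C → rt; then 3, −78 °C; pH 7 buffer, MeOH, 30 % H2O2
Reagents that add atoms: allylmagnesium bromide, C=CC[Mg]Br
Why: Brown allylboration through a chair transition state should deliver allyl to the Re face of the aldehyde and set C5 under reagent control, the ester being inert to the allylborane.

Step 4
Reactants: 4 methyl (3R,5R)-5-hydroxy-3-methyloct-7-enoate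
Product: 5 methyl (3R,5R)-5-[(tert-butyldimethylsilyl)oxy]-3-methyloct-7-enoate
Conditions: TBSOTf, 2,6-lutidine, CH2Cl2, −78 °C
Reagents that add atoms: tert-butyldimethylsilyl triflate, CC(C)(C)[Si](C)(C)OS(=O)(=O)C(F)(F)F
Why: Silyl ether formation with the silyl triflate is fast at low temperature and forestalls δ‑lactonisation of the hydroxy ester.

Step 5
Reactants: 5 methyl (3R,5R)-5-[(tert-butyldimethylsilyl)oxy]-3-methyloct-7-enoate
Product: 6 methyl (3R,5R)-5-[(tert-butyldimethylsilyl)oxy]-3-methyl-9-oxononanoate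
Conditions: Rh(acac)(CO)2 (1 mol %), BIPHEPHOS (2 mol %), CO/H2 (1:1, 5 bar), THF, 60 °C
Reagents that add atoms: carbon monoxide, [C-]#[O+]
Why: Rhodium‑catalysed hydroformylation with the wide‑bite‑angle bisphosphite should be linear‑selective and place the C9 aldehyde three methylenes from C5.

Step 6
Reactants: 6 methyl (3R,5R)-5-[(tert-butyldimethylsilyl)oxy]-3-methyl-9-oxononanoate
Product: 7 methyl 5-[(tert-butyldimethylsilyl)oxy]-9-hydroxy-3-methyldodec-11-enoate (C3, C5, C9 as in the target)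
Conditions: (+)-Ipc2BOMe (from (−)-α-pinene), allylMgBr, Et2O; then 6, −78 °C; pH 7 buffer, MeOH, 30 % H2O2
Reagents that add atoms: allylmagnesium bromide, C=CC[Mg]Br
Why: Brown allylboration with the same reagent antipode as in step 3 (Re‑face attack) should set C9 under reagent control, the remote C5 centre exerting no bias.

Step 7
Reactants: 7 methyl 5-[(tert-butyldimethylsilyl)oxy]-9-hydroxy-3-methyldodec-11-enoate
Product: 8 methyl 5,9-bis[(tert-butyldimethylsilyl)oxy]-3-methyldodec-11-enoate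
Conditions: TBSOTf, 2,6-lutidine, CH2Cl2, −78 °C
Reagents that add atoms: tert-butyldimethylsilyl triflate, CC(C)(C)[Si](C)(C)OS(=O)(=O)C(F)(F)F
Why: Routine silyl ether formation on the secondary alcohol.

Step 8
Reactants: 8 methyl 5,9-bis[(tert-butyldimethylsilyl)oxy]-3-methyldodec-11-enoate
Product: 9 methyl 5,9-bis[(tert-butyldimethylsilyl)oxy]-3-methyl-13-oxotridecanoate
Conditions: Rh(acac)(CO)2 (1 mol %), BIPHEPHOS (2 mol %), CO/H2 (1:1, 5 bar), THF, 60 °C
Reagents that add atoms: carbon monoxide, [C-]#[O+]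
Why: Linear‑selective hydroformylation as in step 5 should give the C13 aldehyde.

Step 9
Reactants: 9 methyl 5,9-bis[(tert-butyldimethylsilyl)oxy]-3-methyl-13-oxotridecanoate
Product: 10 methyl 5,9-bis[(tert-butyldimethylsilyl)oxy]-13-hydroxy-3-methylhexadec-15-enoate (C13 as in the target)
Conditions: (−)-Ipc2BOMe (from (+)-α-pinene), allylMgBr, Et2O; then 9, −78 °C; pH 7 buffer, MeOH, 30 % H2O2
Reagents that add atoms: allylmagnesium bromide, C=CC[Mg]Br
Why: Brown allylboration with the antipodal reagent (Si‑face attack) should set C13 in the sense opposite to C5 and C9, as the target requires.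

Step 10
Reactants: 10 methyl 5,9-bis[(tert-butyldimethylsilyl)oxy]-13-hydroxy-3-methylhexadec-15-enoate
Product: 11 methyl 5,9,13-tris[(tert-butyldimethylsilyl)oxy]-3-methylhexadec-15-enoate
Conditions: TBSOTf, 2,6-lutidine, CH2Cl2, −78 °C
Reagents that add atoms: tert-butyldimethylsilyl triflate, CC(C)(C)[Si](C)(C)OS(=O)(=O)C(F)(F)F
Why: Routine silyl ether formation.

Step 11
Reactants: 11 methyl 5,9,13-tris[(tert-butyldimethylsilyl)oxy]-3-methylhexadec-15-enoate
Product: 12 5,9,13-tris[(tert-butyldimethylsilyl)oxy]-3-methylhexadec-15-enoic acid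
Conditions: LiOH, THF/MeOH/H2O, rt; then 1 M HCl to pH 4, 0 °C
Reagents that add atoms: lithium hydroxide, [Li+].[OH-]
Why: Saponification of the unhindered methyl ester; silyl ethers and the terminal alkene are stable to aqueous hydroxide.

Step 12
Reactants: 12 5,9,13-tris[(tert-butyldimethylsilyl)oxy]-3-methylhexadec-15-enoic acid
Product: 13 5,9,13-tris[(tert-butyldimethylsilyl)oxy]-3-methyl-17-oxoheptadecanoic acid (C1–C17 aldehyde acid)
Conditions: Rh(acac)(CO)2 (1 mol %), BIPHEPHOS (2 mol %), CO/H2 (1:1, 5 bar), THF, 60 °C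
Reagents that add atoms: carbon monoxide, [C-]#[O+]
Why: Linear‑selective hydroformylation tolerates the free carboxylic acid and should give the C17 aldehyde directly.

**Common building block and C18–C25 aldehyde (steps 13–16)**

Step 13
Reactants: 14 (S)-2-(but-3-en-1-yl)oxirane
Product: 15 (S)-1-(trimethylsilyl)oct-7-en-1-yn-4-ol
Conditions: (trimethylsilyl)acetylene, n-BuLi, THF, −78 °C; BF3·OEt2; then 14, −78 °C
Reagents that add atoms: (trimethylsilyl)acetylene, C#C[Si](C)(C)C
Why: BF3‑promoted SN2 opening of the terminal epoxide by the lithium acetylide occurs at the unsubstituted carbon, so the stereocentre (later C21 and C29) is not touched.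

Step 14
Reactants: 15 (S)-1-(trimethylsilyl)oct-7-en-1-yn-4-ol
Product: 16 (S)-tert-butyldimethyl{[1-(trimethylsilyl)oct-7-en-1-yn-4-yl]oxy}silane
Conditions: TBSOTf, 2,6-lutidine, CH2Cl2, −78 °C
Reagents that add atoms: tert-butyldimethylsilyl triflate, CC(C)(C)[Si](C)(C)OS(=O)(=O)C(F)(F)F
Why: Routine silyl ether formation.

Step 15
Reactants: 16 (S)-tert-butyldimethyl{[1-(trimethylsilyl)oct-7-en-1-yn-4-yl]oxy}silane
Product: 18 (S)-5-[(tert-butyldimethylsilyl)oxy]oct-7-yn-1-ol, via B-alkyl-9-BBN adduct 17 (not isolated)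
Conditions: 9-BBN, THF, 0 °C → rt; then 3 M NaOH, 30 % H2O2, MeOH, 0 °C → rt
Reagents that add atoms: hydrogen peroxide, OO
Why: Hydroboration–oxidation: 9-BBN adds anti‑Markovnikov to the monosubstituted alkene far faster than to the silyl‑capped alkyne, and the methanolic hydroxide of the oxidative stage also cleaves the alkynyl C–Si bond.

Step 16
Reactants: 18 (S)-5-[(tert-butyldimethylsilyl)oxy]oct-7-yn-1-ol
Product: 19 (S)-5-[(tert-butyldimethylsilyl)oxy]oct-7-ynal (C18–C25 aldehyde)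
Conditions: TEMPO (10 mol %), PhI(OAc)2, CH2Cl2, rt
Reagents that add atoms: none
Why: Oxoammonium (TEMPO) oxidation to the aldehyde; the terminal alkyne and silyl ether are inert.

**C26–C40 ketone (steps 17–25)**

Step 17
Reactants: 15 (S)-1-(trimethylsilyl)oct-7-en-1-yn-4-ol
Product: 20 (S)-[4-(benzyloxy)oct-7-en-1-yn-1-yl]trimethylsilane
Conditions: benzyl 2,2,2-trichloroacetimidate, TfOH (5 mol %), cyclohexane/CH2Cl2, 0 °C → rt
Reagents that add atoms: benzyl 2,2,2-trichloroacetimidate, ClC(Cl)(Cl)C(=N)OCc1ccccc1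
Why: Acid‑catalysed imidate benzylation avoids an alkoxide (no silyl migration from the alkyne) and installs the β‑alkoxy group needed for 1,5‑induction in step 26.

Step 18
Reactants: 20 (S)-[4-(benzyloxy)oct-7-en-1-yn-1-yl]trimethylsilane
Product: 22 (S)-5-(benzyloxy)oct-7-yn-1-ol, via B-alkyl-9-BBN adduct 21 (not isolated)
Conditions: 9-BBN, THF, 0 °C → rt; then 3 M NaOH, 30 % H2O2, MeOH, 0 °C → rt
Reagents that add atoms: hydrogen peroxide, OO
Why: Hydroboration–oxidation with concurrent alkynyl desilylation, as in step 15.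

Step 19
Reactants: 22 (S)-5-(benzyloxy)oct-7-yn-1-ol
Product: 23 (S)-5-(benzyloxy)oct-7-ynal
Conditions: TEMPO (10 mol %), PhI(OAc)2, CH2Cl2, rt
Reagents that add atoms: none
Why: Oxoammonium (TEMPO) oxidation to the C33 aldehyde.

Step 20
Reactants: 23 (S)-5-(benzyloxy)oct-7-ynal
Product: 24 (4S,8S)-8-(benzyloxy)undec-1-en-10-yn-4-ol
Conditions: (+)-Ipc2BOMe (from (−)-α-pinene), allylMgBr, Et2O; then 23, −78 °C; pH 7 buffer, MeOH, 30 % H2O2
Reagents that add atoms: allylmagnesium bromide, C=CC[Mg]Br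
Why: Brown allylboration (Re‑face attack) should set C33 under reagent control; the terminal alkyne does not react with the allylborane.

Step 21
Reactants: 24 (4S,8S)-8-(benzyloxy)undec-1-en-10-yn-4-ol
Product: 25 {[(4S,8S)-8-(benzyloxy)undec-1-en-10-yn-4-yl]oxy}(tert-butyl)dimethylsilane
Conditions: TBSOTf, 2,6-lutidine, CH2Cl2, −78 °C
Reagents that add atoms: tert-butyldimethylsilyl triflate, CC(C)(C)[Si](C)(C)OS(=O)(=O)C(F)(F)F
Why: Routine silyl ether formation.

Step 22
Reactants: 25 {[(4S,8S)-8-(benzyloxy)undec-1-en-10-yn-4-yl]oxy}(tert-butyl)dimethylsilane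
Product: 26 (4S,8S)-4-(benzyloxy)-8-[(tert-butyldimethylsilyl)oxy]undec-10-en-2-one
Conditions: Ph3PAuNTf2 (2 mol %), H2O (5 equiv), 1,4-dioxane, 60 °C
Reagents that add atoms: water, O
Why: Gold‑catalysed Markovnikov hydration of the terminal alkyne should give the C27 methyl ketone; the alkynophilic catalyst leaves the terminal alkene and the ethers alone.

Step 23
Reactants: 26 (4S,8S)-4-(benzyloxy)-8-[(tert-butyldimethylsilyl)oxy]undec-10-en-2-one
Product: 28 (3S,7S)-7-(benzyloxy)-3-[(tert-butyldimethylsilyl)oxy]-9-oxodecanal, via secondary ozonide 27 (not isolated)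
Conditions: O3, CH2Cl2, −78 °C, to a faint blue end point; then PPh3, −78 °C → rt
Reagents that add atoms: ozone, [O-][O+]=O
Why: Ozonolysis with reductive work‑up cleaves the only alkene to the C35 aldehyde; the ketone is inert.

Step 24
Reactants: 28 (3S,7S)-7-(benzyloxy)-3-[(tert-butyldimethylsilyl)oxy]-9-oxodecanal
Product: 29 4-(benzyloxy)-8-[(tert-butyldimethylsilyl)oxy]-10-hydroxy-11-methyltridec-12-en-2-one (C35 hydroxyl and C36 methyl anti, as in the target)
Conditions: (E)-but-2-ene, KOtBu, n-BuLi, THF, −78 → −45 °C; (−)-Ipc2BOMe (from (+)-α-pinene), −78 °C; BF3·OEt2; then 28, −78 °C; pH 7 buffer, MeOH, 30 % H2O2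
Reagents that add atoms: (E)-but-2-ene, C/C=C/C
Why: Brown (E)-crotylboration: the chair transition state turns the E geometry into the anti C35/C36 relationship, Si‑face attack fixes the absolute sense, and at −78 °C the crotylborane reacts with the aldehyde far faster than with the methyl ketone.

Step 25
Reactants: 29 4-(benzyloxy)-8-[(tert-butyldimethylsilyl)oxy]-10-hydroxy-11-methyltridec-12-en-2-one
Product: 30 (E)-4-(benzyloxy)-8-[(tert-butyldimethylsilyl)oxy]-10-hydroxy-11-methylpentadec-12-en-2-one (C26–C40 ketone)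
Conditions: (Z)-hex-3-ene (10 equiv), second-generation Grubbs catalyst RuCl2(H2IMes)(PCy3)(=CHPh) (5 mol %), CH2Cl2, 40 °C
Reagents that add atoms: (Z)-hex-3-ene, CC/C=C\CC
Why: Olefin cross‑metathesis with an excess of the symmetrical internal olefin converts the vinyl group into a but-1-enyl group (C37–C40); the alkene geometry is irrelevant because step 32 saturates it.

**Fragment union and iodoalkene (steps 26–29)**

Step 26
Reactants: 30 (E)-4-(benzyloxy)-8-[(tert-butyldimethylsilyl)oxy]-10-hydroxy-11-methylpentadec-12-en-2-one; 19 (S)-5-[(tert-butyldimethylsilyl)oxy]oct-7-ynal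
Product: 32 C18–C40 β-hydroxy ketone (C25 hydroxyl; C27 ketone; C29 benzyl ether; C21 and C33 TBS ethers; free C35 hydroxyl; C18≡C19 alkyne), via dibutylboron enolate 31 (not isolated)
Conditions: Bu2BOTf (2.2 equiv), iPr2NEt (2.5 equiv), Et2O, −78 °C; then 19, −78 → −20 °C; pH 7 buffer, MeOH, 30 % H2O2
Reagents that add atoms: none
Why: Boron‑mediated 1,5‑anti aldol reaction of a β‑alkoxy methyl ketone: kinetic enolisation at the methyl group and induction from the C29 benzyloxy group should set C25 anti to C29, the remote C35 hydroxyl being masked in the flask as its dibutylborinate and released on work‑up.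

Step 27
Reactants: 32 C18–C40 β-hydroxy ketone
Product: 33 C18–C40 syn-C25,C27-diol
Conditions: Et2BOMe, NaBH4, THF/MeOH (4:1), −78 °C; AcOH quench; MeOH azeotrope
Reagents that add atoms: none
Why: Narasaka–Prasad reduction: external hydride attacks the diethylboron chelate of the β‑hydroxy ketone axially, which should set C27 syn to C25 and hence anti to C29.

Step 28
Reactants: 33 C18–C40 syn-C25,C27-diol
Product: 34 C25,C27-acetonide of 33 (free C35 hydroxyl, terminal alkyne)
Conditions: 2,2-dimethoxypropane (1.5 equiv), PPTS (cat.), CH2Cl2, 0 °C → rt; aqueous NaHCO3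
Reagents that add atoms: 2,2-dimethoxypropane, COC(C)(C)OC
Why: Acetonide formation (ketal exchange) is favoured for the syn‑1,3‑diol, whose dioxane chair carries both substituents equatorially, whereas the isolated, hindered C35 hydroxyl cannot form a cyclic ketal.

Step 29
Reactants: 34 C25,C27-acetonide of 33
Product: 36 C18–C40 (E)-C18-iodoalkene with free C35 hydroxyl, via alkenylzirconocene 35 (not isolated)
Conditions: Cp2Zr(H)Cl (2.3 equiv), THF, 0 °C → rt; then I2, THF, −78 → 0 °C, to a persistent colour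
Reagents that add atoms: iodine, II
Why: Hydrozirconation–iodination: syn addition of Zr–H places zirconium on the terminal alkyne carbon and iodinolysis with retention should give the (E)-alkenyl iodide; one equivalent is consumed by the C35 hydroxyl as its zirconium alkoxide, and the hindered internal C37=C38 alkene reacts far more slowly.

**Endgame (steps 30–33)**

Step 30
Reactants: 36 C18–C40 (E)-C18-iodoalkene with free C35 hydroxyl; 13 5,9,13-tris[(tert-butyldimethylsilyl)oxy]-3-methyl-17-oxoheptadecanoic acid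
Product: 38 seco ester (C35 ester of 36 and 13, carrying the C17 aldehyde and the C18 alkenyl iodide), via mixed anhydride 37 (not isolated)
Conditions: 2,4,6-trichlorobenzoyl chloride, Et3N, THF, rt; then 36, DMAP, toluene, rt
Reagents that add atoms: none
Why: Yamaguchi esterification: DMAP attacks the mixed anhydride at the aliphatic carbonyl and the acylpyridinium acylates the only free hydroxyl (C35), forming the future lactone ester with retention at C35.

Step 31
Reactants: 38 seco ester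
Product: 39 macrocyclic (17S)-allylic alcohol (36-membered lactone; (E)-C18=C19; TBS ethers at C5, C9, C13, C21, C33; C25/C27 acetonide; C29 benzyl ether)
Conditions: CrCl2 (10 equiv), chiral sulfonamide–oxazoline ligand N-[2-(4-isopropyl-4,5-dihydrooxazol-2-yl)-6-methylphenyl]methanesulfonamide (antipode giving Re-face addition, 11 equiv), Et3N (11 equiv), NiCl2 (cat.), THF/MeCN, rt; 38 added by syringe pump to about 1 mM; aqueous sodium serinate work-up
Reagents that add atoms: none
Why: Zerovalent nickel, formed from NiCl2 and divalent chromium, inserts into the C18–I bond with retention of the E geometry and passes the alkenyl group to trivalent chromium, and the alkenylchromium adds to the C17 aldehyde inside the coordination sphere of the chromium‑bound chiral ligand (Nozaki–Hiyama–Kishi reaction). The closest known reaction type is the Ni/Cr‑mediated alkenyl iodide–aldehyde macrocyclisation in its ligand‑controlled asymmetric form. The 36‑membered ring (C1–C35 plus the lactone oxygen) closes by a 36‑exo‑trig addition to the carbonyl group; the ring is essentially strain‑free, so closure depends on dilution alone. The new stereocentre C17 lies four bonds from both C13 and C21, so the substrate offers no useful bias and the 17S configuration (Re‑face attack) is set by the ligand antipode, both antipodes being available from D‑ or L‑valinol. The step needs chemoselectivity for the aldehyde over the ester (organochromium reagents do not add to esters), tolerance of the silyl, benzyl and acetonide groups, and intramolecular over intermolecular coupling, which slow addition to high dilution should secure. The geometry of the C18=C19 alkene has no consequence because step 32 saturates it.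

Step 32
Reactants: 39 macrocyclic (17S)-allylic alcohol
Product: 40 saturated macrolide (5,9,13,21,33-penta-O-TBS, 25,27-O-isopropylidene derivative of the target)
Conditions: H2 (1 atm), Pd(OH)2/C, EtOAc/EtOH, rt
Reagents that add atoms: none
Why: Heterogeneous catalytic hydrogenation should saturate the C18=C19 and C37=C38 alkenes and hydrogenolyse the C29 benzyl ether in one operation without touching any stereocentre.

Step 33
Reactants: 40 saturated macrolide
Product: 41 CNP0225459.2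
Conditions: 48 % aqueous HF, MeCN/THF, 0 °C → rt; NaHCO3 quench
Reagents that add atoms: none
Why: Global deprotection: aqueous HF cleaves the five silyl ethers and hydrolyses the acetonide under conditions mild enough to leave the macrolactone unopened and untransposed.

**Compound list**

1 | methyl hydrogen (R)-3-methylglutarate | OC(=O)C[C@@H](C)CC(=O)OC | starting material
2 | methyl (3R)-5-hydroxy-3-methylpentanoate | OCC[C@@H](C)CC(=O)OC | intermediate
3 | methyl (3R)-3-methyl-5-oxopentanoate | O=CC[C@@H](C)CC(=O)OC | intermediate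
4 | methyl (3R,5R)-5-hydroxy-3-methyloct-7-enoate | C=CC[C@@H](O)C[C@@H](C)CC(=O)OC | intermediate
5 | methyl (3R,5R)-5-[(tert-butyldimethylsilyl)oxy]-3-methyloct-7-enoate | C=CC[C@@H](O[Si](C)(C)C(C)(C)C)C[C@@H](C)CC(=O)OC | intermediate
6 | methyl (3R,5R)-5-[(tert-butyldimethylsilyl)oxy]-3-methyl-9-oxononanoate | O=CCCC[C@@H](O[Si](C)(C)C(C)(C)C)C[C@@H](C)CC(=O)OC | intermediate
7 | methyl 5-[(tert-butyldimethylsilyl)oxy]-9-hydroxy-3-methyldodec-11-enoate (C3, C5, C9 as in target) | C=CC[C@@H](O)CCC[C@@H](O[Si](C)(C)C(C)(C)C)C[C@@H](C)CC(=O)OC | intermediate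
8 | methyl 5,9-bis[(tert-butyldimethylsilyl)oxy]-3-methyldodec-11-enoate | C=CC[C@@H](O[Si](C)(C)C(C)(C)C)CCC[C@@H](O[Si](C)(C)C(C)(C)C)C[C@@H](C)CC(=O)OC | intermediate
9 | methyl 5,9-bis[(tert-butyldimethylsilyl)oxy]-3-methyl-13-oxotridecanoate | O=CCCC[C@@H](O[Si](C)(C)C(C)(C)C)CCC[C@@H](O[Si](C)(C)C(C)(C)C)C[C@@H](C)CC(=O)OC | intermediate
10 | methyl 5,9-bis[(tert-butyldimethylsilyl)oxy]-13-hydroxy-3-methylhexadec-15-enoate (C13 as in target) | C=CC[C@H](O)CCC[C@@H](O[Si](C)(C)C(C)(C)C)CCC[C@@H](O[Si](C)(C)C(C)(C)C)C[C@@H](C)CC(=O)OC | intermediate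
11 | methyl 5,9,13-tris[(tert-butyldimethylsilyl)oxy]-3-methylhexadec-15-enoate | C=CC[C@H](O[Si](C)(C)C(C)(C)C)CCC[C@@H](O[Si](C)(C)C(C)(C)C)CCC[C@@H](O[Si](C)(C)C(C)(C)C)C[C@@H](C)CC(=O)OC | intermediate
12 | 5,9,13-tris[(tert-butyldimethylsilyl)oxy]-3-methylhexadec-15-enoic acid | C=CC[C@H](O[Si](C)(C)C(C)(C)C)CCC[C@@H](O[Si](C)(C)C(C)(C)C)CCC[C@@H](O[Si](C)(C)C(C)(C)C)C[C@@H](C)CC(=O)O | intermediate
13 | 5,9,13-tris[(tert-butyldimethylsilyl)oxy]-3-methyl-17-oxoheptadecanoic acid (C1–C17 aldehyde acid) | O=CCCC[C@H](O[Si](C)(C)C(C)(C)C)CCC[C@@H](O[Si](C)(C)C(C)(C)C)CCC[C@@H](O[Si](C)(C)C(C)(C)C)C[C@@H](C)CC(=O)O | intermediate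
14 | (S)-2-(but-3-en-1-yl)oxirane [(S)-1,2-epoxy-5-hexene] | C=CCC[C@H]1CO1 | starting material
15 | (S)-1-(trimethylsilyl)oct-7-en-1-yn-4-ol | C=CCC[C@H](O)CC#C[Si](C)(C)C | intermediate
16 | (S)-tert-butyldimethyl{[1-(trimethylsilyl)oct-7-en-1-yn-4-yl]oxy}silane | C=CCC[C@H](O[Si](C)(C)C(C)(C)C)CC#C[Si](C)(C)C | intermediate
17 | B-alkyl-9-BBN adduct of 16 (boron on the terminal carbon) | C1CCC2CCCC1B2CCCC[C@H](O[Si](C)(C)C(C)(C)C)CC#C[Si](C)(C)C | intermediate (not isolated)
18 | (S)-5-[(tert-butyldimethylsilyl)oxy]oct-7-yn-1-ol | OCCCC[C@H](O[Si](C)(C)C(C)(C)C)CC#C | intermediate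
19 | (S)-5-[(tert-butyldimethylsilyl)oxy]oct-7-ynal (C18–C25 aldehyde) | O=CCCC[C@H](O[Si](C)(C)C(C)(C)C)CC#C | intermediate
20 | (S)-[4-(benzyloxy)oct-7-en-1-yn-1-yl]trimethylsilane | C=CCC[C@H](OCc1ccccc1)CC#C[Si](C)(C)C | intermediate
21 | B-alkyl-9-BBN adduct of 20 | C1CCC2CCCC1B2CCCC[C@H](OCc1ccccc1)CC#C[Si](C)(C)C | intermediate (not isolated)
22 | (S)-5-(benzyloxy)oct-7-yn-1-ol | OCCCC[C@H](OCc1ccccc1)CC#C | intermediate
23 | (S)-5-(benzyloxy)oct-7-ynal | O=CCCC[C@H](OCc1ccccc1)CC#C | intermediate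
24 | (4S,8S)-8-(benzyloxy)undec-1-en-10-yn-4-ol | C=CC[C@@H](O)CCC[C@H](OCc1ccccc1)CC#C | intermediate
25 | {[(4S,8S)-8-(benzyloxy)undec-1-en-10-yn-4-yl]oxy}(tert-butyl)dimethylsilane | C=CC[C@@H](O[Si](C)(C)C(C)(C)C)CCC[C@H](OCc1ccccc1)CC#C | intermediate
26 | (4S,8S)-4-(benzyloxy)-8-[(tert-butyldimethylsilyl)oxy]undec-10-en-2-one | C=CC[C@@H](O[Si](C)(C)C(C)(C)C)CCC[C@H](OCc1ccccc1)CC(C)=O | intermediate
27 | secondary ozonide (1,2,4-trioxolane) of 26 | C1OC(OO1)C[C@@H](O[Si](C)(C)C(C)(C)C)CCC[C@H](OCc1ccccc1)CC(C)=O | intermediate (not isolated)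
28 | (3S,7S)-7-(benzyloxy)-3-[(tert-butyldimethylsilyl)oxy]-9-oxodecanal | O=CC[C@@H](O[Si](C)(C)C(C)(C)C)CCC[C@H](OCc1ccccc1)CC(C)=O | intermediate
29 | 4-(benzyloxy)-8-[(tert-butyldimethylsilyl)oxy]-10-hydroxy-11-methyltridec-12-en-2-one (C29, C33, C35, C36 as in target) | C=C[C@H](C)[C@H](O)C[C@@H](O[Si](C)(C)C(C)(C)C)CCC[C@H](OCc1ccccc1)CC(C)=O | intermediate
30 | (E)-4-(benzyloxy)-8-[(tert-butyldimethylsilyl)oxy]-10-hydroxy-11-methylpentadec-12-en-2-one (C26–C40 ketone; E drawn, Z tolerated) | CC/C=C/[C@H](C)[C@H](O)C[C@@H](O[Si](C)(C)C(C)(C)C)CCC[C@H](OCc1ccccc1)CC(C)=O | intermediate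
31 | dibutylboron enolate of 30 (C35 hydroxyl as dibutylborinate) | CC/C=C/[C@H](C)[C@H](OB(CCCC)CCCC)C[C@@H](O[Si](C)(C)C(C)(C)C)CCC[C@H](OCc1ccccc1)CC(=C)OB(CCCC)CCCC | intermediate (not isolated)
32 | C18–C40 β-hydroxy ketone (C25 hydroxyl, C27 ketone) | CC/C=C/[C@H](C)[C@H](O)C[C@@H](O[Si](C)(C)C(C)(C)C)CCC[C@H](OCc1ccccc1)CC(=O)C[C@@H](O)CCC[C@H](O[Si](C)(C)C(C)(C)C)CC#C | intermediate
33 | C18–C40 syn-C25,C27-diol | CC/C=C/[C@H](C)[C@H](O)C[C@@H](O[Si](C)(C)C(C)(C)C)CCC[C@H](OCc1ccccc1)C[C@@H](O)C[C@@H](O)CCC[C@H](O[Si](C)(C)C(C)(C)C)CC#C | intermediate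
34 | C25,C27-acetonide of 33 | CC/C=C/[C@H](C)[C@H](O)C[C@@H](O[Si](C)(C)C(C)(C)C)CCC[C@H](OCc1ccccc1)C[C@@H](OC(C)(C)O2)C[C@@H]2CCC[C@H](O[Si](C)(C)C(C)(C)C)CC#C | intermediate
35 | (E)-C18 alkenylzirconocene chloride of 34 (C35 as zirconium alkoxide) | CC/C=C/[C@H](C)[C@H](O[Zr](Cl)(C1C=CC=C1)C1C=CC=C1)C[C@@H](O[Si](C)(C)C(C)(C)C)CCC[C@H](OCc1ccccc1)C[C@@H](OC(C)(C)O2)C[C@@H]2CCC[C@H](O[Si](C)(C)C(C)(C)C)C/C=C/[Zr](Cl)(C1C=CC=C1)C1C=CC=C1 | intermediate (not isolated)
36 | C18–C40 (E)-C18-iodoalkene with free C35 hydroxyl | CC/C=C/[C@H](C)[C@H](O)C[C@@H](O[Si](C)(C)C(C)(C)C)CCC[C@H](OCc1ccccc1)C[C@@H](OC(C)(C)O2)C[C@@H]2CCC[C@H](O[Si](C)(C)C(C)(C)C)C/C=C/I | intermediate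
37 | mixed 2,4,6-trichlorobenzoic anhydride of 13 | O=CCCC[C@H](O[Si](C)(C)C(C)(C)C)CCC[C@@H](O[Si](C)(C)C(C)(C)C)CCC[C@@H](O[Si](C)(C)C(C)(C)C)C[C@@H](C)CC(=O)OC(=O)c1c(Cl)cc(Cl)cc1Cl | intermediate (not isolated)
38 | seco ester (C35 ester of 36 and 13; C17 aldehyde, C18 alkenyl iodide) | CC/C=C/[C@H](C)[C@H](OC(=O)C[C@H](C)C[C@H](O[Si](C)(C)C(C)(C)C)CCC[C@H](O[Si](C)(C)C(C)(C)C)CCC[C@@H](O[Si](C)(C)C(C)(C)C)CCCC=O)C[C@@H](O[Si](C)(C)C(C)(C)C)CCC[C@H](OCc1ccccc1)C[C@@H](OC(C)(C)O2)C[C@@H]2CCC[C@H](O[Si](C)(C)C(C)(C)C)C/C=C/I | intermediate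
39 | macrocyclic (17S)-allylic alcohol (protected 36-membered lactone with (E)-C18=C19) | CC/C=C/[C@H](C)[C@H]1C[C@@H](O[Si](C)(C)C(C)(C)C)CCC[C@H](OCc2ccccc2)C[C@@H](OC(C)(C)O3)C[C@@H]3CCC[C@H](O[Si](C)(C)C(C)(C)C)C/C=C/[C@@H](O)CCC[C@H](O[Si](C)(C)C(C)(C)C)CCC[C@@H](O[Si](C)(C)C(C)(C)C)CCC[C@@H](O[Si](C)(C)C(C)(C)C)C[C@@H](C)CC(=O)O1 | intermediate
40 | saturated macrolide (5,9,13,21,33-penta-O-TBS, 25,27-O-isopropylidene derivative of the target) | CCCC[C@H](C)[C@H]1C[C@@H](O[Si](C)(C)C(C)(C)C)CCC[C@H](O)C[C@@H](OC(C)(C)O2)C[C@@H]2CCC[C@H](O[Si](C)(C)C(C)(C)C)CCC[C@@H](O)CCC[C@H](O[Si](C)(C)C(C)(C)C)CCC[C@@H](O[Si](C)(C)C(C)(C)C)CCC[C@@H](O[Si](C)(C)C(C)(C)C)C[C@@H](C)CC(=O)O1 | intermediate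
41 | CNP0225459.2, (3R,5R,9R,13S,17S,21R,25S,27S,29S,33S,35R,36S)-5,9,13,17,21,25,27,29,33-nonahydroxy-3,36-dimethyltetracontan-35-olide | CCCC[C@H](C)[C@H]1C[C@@H](O)CCC[C@H](O)C[C@@H](O)C[C@@H](O)CCC[C@H](O)CCC[C@@H](O)CCC[C@H](O)CCC[C@@H](O)CCC[C@@H](O)C[C@@H](C)CC(=O)O1 | target

**Step count and risks**

Total steps: 33. Longest linear sequence: 18 steps (14 → 41 through steps 13, 17–29 and 30–33); the C1–C17 branch runs 16 steps to the target.

Steps most likely to fail:

1. Step 31. The chromium‑bound ligand may discriminate poorly between the two faces of the C17 carbonyl, and intermolecular coupling may compete with ring closure. Fallback: setting out from 38, a ligand‑free Ni/Cr macrocyclisation (CrCl2, catalytic NiCl2, DMSO/THF, high dilution) would give 39 together with its C17 epimer, the macrocyclic (17R)-allylic alcohol F1. Oxidation of the mixture with Dess–Martin periodinane would converge both on the macrocyclic C17 enone F2. Corey–Bakshi–Shibata reduction with (R)-2-methyl-CBS-oxazaborolidine and catecholborane (reagent control, alkenyl as the large group) would then return to the route at 39.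

2. Step 30. Acylation of the hindered C35 hydroxyl may be slow enough for the free C17 aldehyde to enolise or self‑condense under the amine bases. Fallback: setting out from 11, hydroformylation under the conditions of step 12 would give the C17 aldehyde methyl ester F3, and acetalisation (HC(OMe)3, MeOH, PPTS) the dimethyl acetal methyl ester F4. Saponification (LiOH) would give the dimethyl acetal acid F5, and Yamaguchi esterification with 36 the acetal seco ester F6. Chemoselective acetal cleavage (TESOTf, 2,4,6-collidine, CH2Cl2; then H2O), which spares the acetonide and the silyl ethers, would return to the route at 38.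

3. Step 32. Palladium may isomerise the C17 allylic alcohol to the ketone or cleave its C–O bond before the alkene is saturated, and benzyl ether cleavage may stall. Fallback: setting out from 39, diimide reduction (2-nitrobenzenesulfonyl hydrazide, Et3N, CH2Cl2) would saturate both alkenes without metal hydride chemistry to give the saturated C29 benzyl ether macrolide F7. Hydrogenolysis (H2, Pd/C, EtOAc), now with no allylic system present, would return to the route at 40.

Further compounds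

F1 | step 31 | macrocyclic (17R)-allylic alcohol (C17 epimer of 39) | CC/C=C/[C@H](C)[C@H]1C[C@@H](O[Si](C)(C)C(C)(C)C)CCC[C@H](OCc2ccccc2)C[C@@H](OC(C)(C)O3)C[C@@H]3CCC[C@H](O[Si](C)(C)C(C)(C)C)C/C=C/[C@H](O)CCC[C@H](O[Si](C)(C)C(C)(C)C)CCC[C@@H](O[Si](C)(C)C(C)(C)C)CCC[C@@H](O[Si](C)(C)C(C)(C)C)C[C@@H](C)CC(=O)O1
F2 | step 31 | macrocyclic C17 enone | CC/C=C/[C@H](C)[C@H]1C[C@@H](O[Si](C)(C)C(C)(C)C)CCC[C@H](OCc2ccccc2)C[C@@H](OC(C)(C)O3)C[C@@H]3CCC[C@H](O[Si](C)(C)C(C)(C)C)C/C=C/C(=O)CCC[C@H](O[Si](C)(C)C(C)(C)C)CCC[C@@H](O[Si](C)(C)C(C)(C)C)CCC[C@@H](O[Si](C)(C)C(C)(C)C)C[C@@H](C)CC(=O)O1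
F3 | step 30 | C17 aldehyde methyl ester (methyl 5,9,13-tris[(tert-butyldimethylsilyl)oxy]-3-methyl-17-oxoheptadecanoate) | O=CCCC[C@H](O[Si](C)(C)C(C)(C)C)CCC[C@@H](O[Si](C)(C)C(C)(C)C)CCC[C@@H](O[Si](C)(C)C(C)(C)C)C[C@@H](C)CC(=O)OC
F4 | step 30 | dimethyl acetal methyl ester | COC(OC)CCC[C@H](O[Si](C)(C)C(C)(C)C)CCC[C@@H](O[Si](C)(C)C(C)(C)C)CCC[C@@H](O[Si](C)(C)C(C)(C)C)C[C@@H](C)CC(=O)OC
F5 | step 30 | dimethyl acetal acid | COC(OC)CCC[C@H](O[Si](C)(C)C(C)(C)C)CCC[C@@H](O[Si](C)(C)C(C)(C)C)CCC[C@@H](O[Si](C)(C)C(C)(C)C)C[C@@H](C)CC(=O)O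
F6 | step 30 | acetal seco ester (C17 dimethyl acetal analogue of 38) | CC/C=C/[C@H](C)[C@H](OC(=O)C[C@H](C)C[C@H](O[Si](C)(C)C(C)(C)C)CCC[C@H](O[Si](C)(C)C(C)(C)C)CCC[C@@H](O[Si](C)(C)C(C)(C)C)CCCC(OC)OC)C[C@@H](O[Si](C)(C)C(C)(C)C)CCC[C@H](OCc1ccccc1)C[C@@H](OC(C)(C)O2)C[C@@H]2CCC[C@H](O[Si](C)(C)C(C)(C)C)C/C=C/I
F7 | step 32 | saturated C29 benzyl ether macrolide | CCCC[C@H](C)[C@H]1C[C@@H](O[Si](C)(C)C(C)(C)C)CCC[C@H](OCc2ccccc2)C[C@@H](OC(C)(C)O3)C[C@@H]3CCC[C@H](O[Si](C)(C)C(C)(C)C)CCC[C@@H](O)CCC[C@H](O[Si](C)(C)C(C)(C)C)CCC[C@@H](O[Si](C)(C)C(C)(C)C)CCC[C@@H](O[Si](C)(C)C(C)(C)C)C[C@@H](C)CC(=O)O1
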